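**Plan**
- Retrosynthetic cuts: C9'–C10' (acylation of a C9' dithiane anion), C5'–C6' (copper-catalysed allyl–alkyl coupling), C6'–C7' (formaldehyde homologation), O1–C8a (palladium C–O closure of ring B) and C4–C4a (B-alkyl Suzuki coupling).
- Enabling feature: chroman C2, its methyl, C3, C4, side-chain C1'–C5' and the 4'-methyl are the ten carbons of (R)-linalool. Its tertiary carbinol already has the C2 configuration and carries no hydrogen, so O1–C8a can be closed on an aryl bromide without touching the C2–O bond.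
- Forward order: the benzene ring (ring A) is bought and halogenated, linalool is attached at C4a, ring B is closed, C5' is oxidised, then C6'–C9' and finally C10'–C12' are added to the chain.
- Stereochemistry: C2 from (R)-linalool; C8' from (R)-3-bromo-2-methylpropan-1-ol; C10' by Corey–Bakshi–Shibata reduction; the E C3'=C4' alkene from the E-selective SeO2 oxidation of the prenyl terminus.

Key step: step 5

Remark: side-chain carbons are numbered C1' (on chroman C2) to C12' (terminal CMe2), and (R)-linalool of high enantiomeric purity is assumed, since its ee is carried unchanged into C2.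

**Route**

Step 1
Reactants: 1 4-amino-3-methylphenol
Product: 2 2-methyl-4-(triisopropylsilyloxy)aniline
Conditions: i-Pr3SiCl, imidazole, DMF, rt
Reagents that add atoms: chlorotriisopropylsilane, CC(C)[Si](Cl)(C(C)C)C(C)C
Why: Imidazole-promoted O-silylation is selective for the phenol because any N–Si bond is hydrolysed on work-up, and the bulky aryl triisopropylsilyl ether is chosen to outlast the aqueous phosphate, carbonate and organolithium steps that follow.

Step 2
Reactants: 2 2-methyl-4-(triisopropylsilyloxy)aniline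
Product: 3 2-iodo-6-methyl-4-(triisopropylsilyloxy)aniline
Conditions: N-iodosuccinimide, MeCN, 0 °C, dark
Reagents that add atoms: N-iodosuccinimide, O=C1CCC(=O)N1I
Why: Electrophilic aromatic iodination is directed by the amino group, the strongest donor on the ring, whose para position is blocked and whose only free ortho position is the carbon that becomes C4a.

Step 3
Reactants: 3 2-iodo-6-methyl-4-(triisopropylsilyloxy)aniline
Product: 5 (4-bromo-3-iodo-5-methylphenoxy)triisopropylsilane, via arenediazonium bromide 4 (not isolated)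
Conditions: t-BuONO, CuBr2, MeCN, 0 °C → rt
Reagents that add atoms: copper dibromide, Br[Cu]Br
Why: Sandmeyer bromodediazoniation under non-aqueous nitrite ester conditions replaces the amino group by bromine at the future C8a without exposing the aryl silyl ether to aqueous mineral acid.

Step 4
Reactants: 6 (R)-linalool; 5 (4-bromo-3-iodo-5-methylphenoxy)triisopropylsilane
Product: 8 (3R)-1-[2-bromo-3-methyl-5-(triisopropylsilyloxy)phenyl]-3,7-dimethyloct-6-en-3-ol, via alkylborane 7 (not isolated)
Conditions: 9-borabicyclo[3.3.1]nonane (9-BBN), THF, 0 °C → rt; then 5, PdCl2[1,1'-bis(diphenylphosphino)ferrocene] (5 mol %), aq K3PO4, DMF, rt → 45 °C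
Reagents that add atoms: none
Why: Anti-Markovnikov hydroboration by 9-BBN selects the monosubstituted vinyl group over the trisubstituted alkene, and the B-alkyl Suzuki–Miyaura coupling then reacts at the C–I bond well before the hindered C–Br bond, forming C4–C4a without involving the tertiary carbinol stereocentre.

Step 5
Reactants: 8 (3R)-1-[2-bromo-3-methyl-5-(triisopropylsilyloxy)phenyl]-3,7-dimethyloct-6-en-3-ol
Product: 9 (2R)-2,8-dimethyl-2-(4-methylpent-3-enyl)-6-(triisopropylsilyloxy)chroman
Conditions: Pd(OAc)2 (5 mol %), 2-(di-tert-butylphosphino)-1,1'-binaphthyl (6 mol %), Cs2CO3, toluene, 80 °C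
Reagents that add atoms: none
Why: Zerovalent palladium, formed from Pd(OAc)2 and the bulky electron-rich phosphine, inserts into the only carbon–halogen bond (C8a–Br), Cs2CO3 then converts the tertiary alcohol into a palladium-bound alkoxide with loss of bromide, and C–O reductive elimination from divalent palladium forms O1–C8a. The closest known reaction type is the Buchwald-type intramolecular etherification of aryl bromides with tertiary alcohols to give 2,2-disubstituted chromans. Ring B closes as a six-membered ring by reductive elimination from a seven-membered oxapalladacycle, formally a 6-exo attack of the alkoxide oxygen on the aryl carbon. No stereocentre is created; the C2 configuration is that of (R)-linalool and is retained because the C2–O bond is a spectator throughout, whereas an acid-mediated closure would ionise C2. The step needs C–O coupling to outrun reduction of the aryl bromide: the carbinol carbon has no hydrogen, so β-hydride elimination from the alkoxide is impossible, and the bulky ligand both tolerates the di-ortho-substituted C8a (flanked by the C8 methyl and the tether) and speeds reductive elimination. The aryl silyl ether and the remote trisubstituted alkene have no productive pathway to the arylpalladium under anhydrous carbonate.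

Step 6
Reactants: 9 (2R)-2,8-dimethyl-2-(4-methylpent-3-enyl)-6-(triisopropylsilyloxy)chroman
Product: 10 (2E)-5-[(2R)-2,8-dimethyl-6-(triisopropylsilyloxy)chroman-2-yl]-2-methylpent-2-en-1-ol
Conditions: SeO2 (cat.), t-BuOOH, salicylic acid (cat.), CH2Cl2, rt
Reagents that add atoms: tert-butyl hydroperoxide, CC(C)(C)OO
Why: Riley-type allylic oxidation with catalytic SeO2 (ene reaction then [2,3]-sigmatropic shift) hydroxylates the (E)-methyl of the terminal trisubstituted alkene, so C5' is oxygenated and the C3'=C4' double bond is obtained with E geometry.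

Step 7
Reactants: 10 (2E)-5-[(2R)-2,8-dimethyl-6-(triisopropylsilyloxy)chroman-2-yl]-2-methylpent-2-en-1-ol
Product: 11 (2R)-2-[(3E)-5-bromo-4-methylpent-3-enyl]-2,8-dimethyl-6-(triisopropylsilyloxy)chroman
Conditions: CBr4, PPh3, CH2Cl2, 0 °C
Reagents that add atoms: tetrabromomethane, BrC(Br)(Br)Br
Why: Appel bromination converts the primary allylic alcohol into the bromide by SN2 displacement of the oxyphosphonium group under neutral conditions, without allylic transposition or loss of alkene geometry.

Step 8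
Reactants: 12 (R)-3-bromo-2-methylpropan-1-ol
Product: 13 (R)-(3-bromo-2-methylpropoxy)(tert-butyl)dimethylsilane
Conditions: t-BuMe2SiCl, imidazole, CH2Cl2, rt
Reagents that add atoms: tert-butyldimethylsilyl chloride, CC(C)(C)[Si](C)(C)Cl
Why: Imidazole-promoted silylation protects the primary alcohol (the future C9' oxygen) so that the bromide end can be converted into a Grignard reagent.

Step 9
Reactants: 13 (R)-(3-bromo-2-methylpropoxy)(tert-butyl)dimethylsilane
Product: 15 (S)-4-(tert-butyldimethylsilyloxy)-3-methylbutan-1-ol, via Grignard reagent 14 (not isolated)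
Conditions: Mg, THF, 40 °C; then gaseous CH2O (from cracked paraformaldehyde), 0 °C → rt
Reagents that add atoms: formaldehyde (from paraformaldehyde), C=O
Why: Grignard formation followed by addition to monomeric formaldehyde is the classical one-carbon homologation to a primary alcohol, adding C6' while the C8' stereocentre takes no part in either event.

Step 10
Reactants: 15 (S)-4-(tert-butyldimethylsilyloxy)-3-methylbutan-1-ol
Product: 16 (S)-(4-bromo-2-methylbutoxy)(tert-butyl)dimethylsilane
Conditions: CBr4, PPh3, CH2Cl2, 0 °C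
Reagents that add atoms: tetrabromomethane, BrC(Br)(Br)Br
Why: Appel bromination of the unhindered primary alcohol gives the C6' bromide under neutral conditions that the primary silyl ether tolerates.

Step 11
Reactants: 16 (S)-(4-bromo-2-methylbutoxy)(tert-butyl)dimethylsilane; 11 (2R)-2-[(3E)-5-bromo-4-methylpent-3-enyl]-2,8-dimethyl-6-(triisopropylsilyloxy)chroman
Product: 18 (2R)-2-[(3E,8S)-9-(tert-butyldimethylsilyloxy)-4,8-dimethylnon-3-enyl]-2,8-dimethyl-6-(triisopropylsilyloxy)chroman, via Grignard reagent 17 (not isolated)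
Conditions: 16, Mg, THF, rt; then 11, Li2CuCl4 (5 mol %), THF, −78 → 0 °C
Reagents that add atoms: none
Why: Kochi-type Li2CuCl4-catalysed coupling of a primary alkyl Grignard reagent with a primary allylic bromide forms C5'–C6' by attack at the primary carbon with retention of the E alkene, and neither silyl ether reacts with the Grignard reagent.

Step 12
Reactants: 18 (2R)-2-[(3E,8S)-9-(tert-butyldimethylsilyloxy)-4,8-dimethylnon-3-enyl]-2,8-dimethyl-6-(triisopropylsilyloxy)chroman
Product: 19 (2S,6E)-9-[(2R)-2,8-dimethyl-6-(triisopropylsilyloxy)chroman-2-yl]-2,6-dimethylnon-6-en-1-ol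
Conditions: camphor-10-sulfonic acid (cat.), MeOH–CH2Cl2, 0 °C
Reagents that add atoms: none
Why: Acid-catalysed methanolysis removes the primary alkyl tert-butyldimethylsilyl ether, while the aryl triisopropylsilyl ether, which is far more stable to acid, stays in place.

Step 13
Reactants: 19 (2S,6E)-9-[(2R)-2,8-dimethyl-6-(triisopropylsilyloxy)chroman-2-yl]-2,6-dimethylnon-6-en-1-ol
Product: 20 (2S,6E)-9-[(2R)-2,8-dimethyl-6-(triisopropylsilyloxy)chroman-2-yl]-2,6-dimethylnon-6-enal
Conditions: Dess–Martin periodinane, CH2Cl2, 0 °C → rt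
Reagents that add atoms: none
Why: Dess–Martin oxidation gives the aldehyde under near-neutral conditions at or below room temperature, which protects the adjacent C8' stereocentre from epimerisation.

Step 14
Reactants: 20 (2S,6E)-9-[(2R)-2,8-dimethyl-6-(triisopropylsilyloxy)chroman-2-yl]-2,6-dimethylnon-6-enal
Product: 21 (2R)-2-[(3E,8S)-8-(1,3-dithian-2-yl)-4-methylnon-3-enyl]-2,8-dimethyl-6-(triisopropylsilyloxy)chroman
Conditions: HS(CH2)3SH, BF3·OEt2 (cat.), CH2Cl2, −78 → −30 °C
Reagents that add atoms: propane-1,3-dithiol, SCCCS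
Why: Lewis acid-catalysed dithioacetalisation converts the aldehyde into the 1,3-dithiane needed for Corey–Seebach umpolung, with the dithiol present before the acid so that thioacetal formation outpaces any carbonyl–alkene cyclisation.

Step 15
Reactants: 22 3-methylbut-2-enoyl chloride
Product: 23 N-methoxy-N,3-dimethylbut-2-enamide
Conditions: MeNHOMe·HCl, pyridine, CH2Cl2, 0 °C → rt
Reagents that add atoms: N,O-dimethylhydroxylamine hydrochloride, CNOC.Cl
Why: Acylation of N,O-dimethylhydroxylamine by the acid chloride gives the Weinreb amide, an acyl donor that stops at the ketone stage.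

Step 16
Reactants: 21 (2R)-2-[(3E,8S)-8-(1,3-dithian-2-yl)-4-methylnon-3-enyl]-2,8-dimethyl-6-(triisopropylsilyloxy)chroman; 23 N-methoxy-N,3-dimethylbut-2-enamide
Product: 25 1-{2-[(2S,6E)-9-[(2R)-2,8-dimethyl-6-(triisopropylsilyloxy)chroman-2-yl]-6-methylnon-6-en-2-yl]-1,3-dithian-2-yl}-3-methylbut-2-en-1-one, via 2-lithio-1,3-dithiane 24 (not isolated)
Conditions: n-BuLi, THF, −30 °C; then 23, −78 → −20 °C
Reagents that add atoms: none
Why: Corey–Seebach acylation, in which the 2-lithio-1,3-dithiane adds in 1,2 fashion to the Weinreb amide and the chelated tetrahedral adduct survives until work-up, prevents over-addition and creates the C9'–C10' bond with C9' masked as the thioacetal.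

Step 17
Reactants: 25 1-{2-[(2S,6E)-9-[(2R)-2,8-dimethyl-6-(triisopropylsilyloxy)chroman-2-yl]-6-methylnon-6-en-2-yl]-1,3-dithian-2-yl}-3-methylbut-2-en-1-one
Product: 26 (1R)-1-{2-[(2S,6E)-9-[(2R)-2,8-dimethyl-6-(triisopropylsilyloxy)chroman-2-yl]-6-methylnon-6-en-2-yl]-1,3-dithian-2-yl}-3-methylbut-2-en-1-ol
Conditions: (S)-1-methyl-3,3-diphenyltetrahydro-1H,3H-pyrrolo[1,2-c][1,3,2]oxazaborole (0.5 equiv), catecholborane, toluene, −78 → −40 °C
Reagents that add atoms: none
Why: Corey–Bakshi–Shibata reduction sets C10', since the (S)-oxazaborolidine–borane complex should bind the carbonyl oxygen on the side of the smaller 2-methylprop-1-enyl group, away from the fully substituted dithianyl carbon, and deliver hydride to the face that gives the (R)-carbinol, while catecholborane at low temperature leaves both trisubstituted alkenes alone.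

Step 18
Reactants: 26 (1R)-1-{2-[(2S,6E)-9-[(2R)-2,8-dimethyl-6-(triisopropylsilyloxy)chroman-2-yl]-6-methylnon-6-en-2-yl]-1,3-dithian-2-yl}-3-methylbut-2-en-1-ol
Product: 27 (4R,6S,10E)-13-[(2R)-2,8-dimethyl-6-(triisopropylsilyloxy)chroman-2-yl]-4-hydroxy-2,6,10-trimethyltrideca-2,10-dien-5-one
Conditions: MeI, CaCO3, MeCN–H2O (9:1), 40 °C
Reagents that add atoms: water, O
Why: Alkylative thioacetal hydrolysis, in which S-methylation makes the dithiane a leaving group that water displaces via the thionium ion, unmasks the C9' ketone under neutral, non-oxidising conditions that spare the electron-rich arene, the alkenes and the epimerisable C8' and C10' centres.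

Step 19
Reactants: 27 (4R,6S,10E)-13-[(2R)-2,8-dimethyl-6-(triisopropylsilyloxy)chroman-2-yl]-4-hydroxy-2,6,10-trimethyltrideca-2,10-dien-5-one
Product: 28 (4R,6S,10E)-4-hydroxy-13-[(2R)-6-hydroxy-2,8-dimethylchroman-2-yl]-2,6,10-trimethyltrideca-2,10-dien-5-one
Conditions: Bu4NF, AcOH (1:1), THF, 0 °C
Reagents that add atoms: none
Why: Fluoride-mediated desilylation cleaves the aryl Si–O bond readily because phenoxide is a good leaving group, and buffering with acetic acid keeps the medium from enolising the α-hydroxy ketone.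

**Compound list**

1 | 4-amino-3-methylphenol | Cc1cc(O)ccc1N | starting material
2 | 2-methyl-4-(triisopropylsilyloxy)aniline | Cc1cc(O[Si](C(C)C)(C(C)C)C(C)C)ccc1N | intermediate
3 | 2-iodo-6-methyl-4-(triisopropylsilyloxy)aniline | Cc1cc(O[Si](C(C)C)(C(C)C)C(C)C)cc(I)c1N | intermediate
4 | 2-iodo-6-methyl-4-(triisopropylsilyloxy)benzenediazonium bromide | Cc1cc(O[Si](C(C)C)(C(C)C)C(C)C)cc(I)c1[N+]#N.[Br-] | intermediate
5 | (4-bromo-3-iodo-5-methylphenoxy)triisopropylsilane | Cc1cc(O[Si](C(C)C)(C(C)C)C(C)C)cc(I)c1Br | intermediate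
6 | (R)-linalool, (3R)-3,7-dimethylocta-1,6-dien-3-ol | C=C[C@](C)(O)CCC=C(C)C | starting material
7 | 9-[(3S)-3-hydroxy-3,7-dimethyloct-6-enyl]-9-borabicyclo[3.3.1]nonane (same spatial arrangement as in 6; the descriptor changes only through CIP priorities) | CC(C)=CCC[C@@](C)(O)CCB1C2CCCC1CCC2 | intermediate
8 | (3R)-1-[2-bromo-3-methyl-5-(triisopropylsilyloxy)phenyl]-3,7-dimethyloct-6-en-3-ol | CC(C)=CCC[C@@](C)(O)CCc1cc(O[Si](C(C)C)(C(C)C)C(C)C)cc(C)c1Br | intermediate
9 | (2R)-2,8-dimethyl-2-(4-methylpent-3-enyl)-6-(triisopropylsilyloxy)chroman | CC(C)=CCC[C@]1(C)CCc2cc(O[Si](C(C)C)(C(C)C)C(C)C)cc(C)c2O1 | intermediate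
10 | (2E)-5-[(2R)-2,8-dimethyl-6-(triisopropylsilyloxy)chroman-2-yl]-2-methylpent-2-en-1-ol | OC/C(C)=C/CC[C@]1(C)CCc2cc(O[Si](C(C)C)(C(C)C)C(C)C)cc(C)c2O1 | intermediate
11 | (2R)-2-[(3E)-5-bromo-4-methylpent-3-enyl]-2,8-dimethyl-6-(triisopropylsilyloxy)chroman | BrC/C(C)=C/CC[C@]1(C)CCc2cc(O[Si](C(C)C)(C(C)C)C(C)C)cc(C)c2O1 | intermediate
12 | (R)-3-bromo-2-methylpropan-1-ol | OC[C@@H](C)CBr | starting material
13 | (R)-(3-bromo-2-methylpropoxy)(tert-butyl)dimethylsilane | CC(C)(C)[Si](C)(C)OC[C@@H](C)CBr | intermediate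
14 | (R)-[3-(tert-butyldimethylsilyloxy)-2-methylpropyl]magnesium bromide | CC(C)(C)[Si](C)(C)OC[C@@H](C)C[Mg]Br | intermediate
15 | (S)-4-(tert-butyldimethylsilyloxy)-3-methylbutan-1-ol | CC(C)(C)[Si](C)(C)OC[C@@H](C)CCO | intermediate
16 | (S)-(4-bromo-2-methylbutoxy)(tert-butyl)dimethylsilane | CC(C)(C)[Si](C)(C)OC[C@@H](C)CCBr | intermediate
17 | (S)-[4-(tert-butyldimethylsilyloxy)-3-methylbutyl]magnesium bromide | CC(C)(C)[Si](C)(C)OC[C@@H](C)CC[Mg]Br | intermediate
18 | (2R)-2-[(3E,8S)-9-(tert-butyldimethylsilyloxy)-4,8-dimethylnon-3-enyl]-2,8-dimethyl-6-(triisopropylsilyloxy)chroman | CC(C)(C)[Si](C)(C)OC[C@@H](C)CCC/C(C)=C/CC[C@]1(C)CCc2cc(O[Si](C(C)C)(C(C)C)C(C)C)cc(C)c2O1 | intermediate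
19 | (2S,6E)-9-[(2R)-2,8-dimethyl-6-(triisopropylsilyloxy)chroman-2-yl]-2,6-dimethylnon-6-en-1-ol | OC[C@@H](C)CCC/C(C)=C/CC[C@]1(C)CCc2cc(O[Si](C(C)C)(C(C)C)C(C)C)cc(C)c2O1 | intermediate
20 | (2S,6E)-9-[(2R)-2,8-dimethyl-6-(triisopropylsilyloxy)chroman-2-yl]-2,6-dimethylnon-6-enal | O=C[C@@H](C)CCC/C(C)=C/CC[C@]1(C)CCc2cc(O[Si](C(C)C)(C(C)C)C(C)C)cc(C)c2O1 | intermediate
21 | (2R)-2-[(3E,8S)-8-(1,3-dithian-2-yl)-4-methylnon-3-enyl]-2,8-dimethyl-6-(triisopropylsilyloxy)chroman | S1CCCSC1[C@@H](C)CCC/C(C)=C/CC[C@]2(C)CCc3cc(O[Si](C(C)C)(C(C)C)C(C)C)cc(C)c3O2 | intermediate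
22 | 3-methylbut-2-enoyl chloride | CC(C)=CC(=O)Cl | starting material
23 | N-methoxy-N,3-dimethylbut-2-enamide | CON(C)C(=O)C=C(C)C | intermediate
24 | 2-lithio derivative of 21, lithium at the dithiane C2 (C9') | [Li]C1(SCCCS1)[C@@H](C)CCC/C(C)=C/CC[C@]2(C)CCc3cc(O[Si](C(C)C)(C(C)C)C(C)C)cc(C)c3O2 | intermediate
25 | 1-{2-[(2S,6E)-9-[(2R)-2,8-dimethyl-6-(triisopropylsilyloxy)chroman-2-yl]-6-methylnon-6-en-2-yl]-1,3-dithian-2-yl}-3-methylbut-2-en-1-one | CC(C)=CC(=O)C1(SCCCS1)[C@@H](C)CCC/C(C)=C/CC[C@]2(C)CCc3cc(O[Si](C(C)C)(C(C)C)C(C)C)cc(C)c3O2 | intermediate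
26 | (1R)-1-{2-[(2S,6E)-9-[(2R)-2,8-dimethyl-6-(triisopropylsilyloxy)chroman-2-yl]-6-methylnon-6-en-2-yl]-1,3-dithian-2-yl}-3-methylbut-2-en-1-ol | CC(C)=C[C@@H](O)C1(SCCCS1)[C@@H](C)CCC/C(C)=C/CC[C@]2(C)CCc3cc(O[Si](C(C)C)(C(C)C)C(C)C)cc(C)c3O2 | intermediate
27 | (4R,6S,10E)-13-[(2R)-2,8-dimethyl-6-(triisopropylsilyloxy)chroman-2-yl]-4-hydroxy-2,6,10-trimethyltrideca-2,10-dien-5-one | CC(C)=C[C@@H](O)C(=O)[C@@H](C)CCC/C(C)=C/CC[C@]1(C)CCc2cc(O[Si](C(C)C)(C(C)C)C(C)C)cc(C)c2O1 | intermediate
28 | (4R,6S,10E)-4-hydroxy-13-[(2R)-6-hydroxy-2,8-dimethylchroman-2-yl]-2,6,10-trimethyltrideca-2,10-dien-5-one | CC(C)=C[C@@H](O)C(=O)[C@@H](C)CCC/C(C)=C/CC[C@]1(C)CCc2cc(O)cc(C)c2O1 | target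

**Step count and risks**

Total step count: 19. Longest linear sequence: 15 steps (steps 1–7, 11–14 and 16–19, from 4-amino-3-methylphenol).

Steps most likely to fail:

Step 5. Oxidative addition at the di-ortho-substituted C8a–Br bond may be slow, so that hydrodebromination or catalyst decomposition overtakes C–O bond formation. The fallback sets out from 8 and changes both the halide and the metal. An aromatic Finkelstein exchange (CuI cat., NaI, trans-N,N'-dimethylcyclohexane-1,2-diamine, dioxane, 110 °C) should give the aryl iodide (3R)-1-[2-iodo-3-methyl-5-(triisopropylsilyloxy)phenyl]-3,7-dimethyloct-6-en-3-ol F1. This would then be closed by a copper-mediated Ullmann-type etherification (CuI, 3,4,7,8-tetramethyl-1,10-phenanthroline, Cs2CO3, toluene, 110 °C). That closure forms the same O1–C8a bond, again leaves C2–O untouched, and returns to the route at 9.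

Step 16. The hindered, strongly basic dithianyl anion may abstract a γ-proton from the methyl groups of the amide instead of adding to its carbonyl, which would return 21 after work-up. The fallback sets out from 21. The same anion 24 would be added to 3-methylbut-2-enal, a more electrophilic and less readily deprotonated partner, giving the carbinol 1-{2-[(2S,6E)-9-[(2R)-2,8-dimethyl-6-(triisopropylsilyloxy)chroman-2-yl]-6-methylnon-6-en-2-yl]-1,3-dithian-2-yl}-3-methylbut-2-en-1-ol as a mixture of C10' epimers F2. Parikh–Doering oxidation (SO3·pyridine, DMSO, i-Pr2NEt), which tolerates the dithiane, would then return to the route at 25.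

Step 17. Facial discrimination may be poor if the alkenyl and dithianyl flanks of the ketone are not differentiated strongly enough by the catalyst, or if catalyst control is opposed by the C8' centre. The fallback sets out from 25 and replaces reagent control by separation and recycling. Luche reduction (NaBH4, CeCl3·7H2O, MeOH, −78 °C) should give 26 together with its C10' epimer (1S)-1-{2-[(2S,6E)-9-[(2R)-2,8-dimethyl-6-(triisopropylsilyloxy)chroman-2-yl]-6-methylnon-6-en-2-yl]-1,3-dithian-2-yl}-3-methylbut-2-en-1-ol F3. The two are diastereomers and should be separable by chromatography. F3 would be returned to 25 by Parikh–Doering oxidation and resubmitted, and the route is rejoined at 26.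

**Further compounds**

F1 | step 5 | (3R)-1-[2-iodo-3-methyl-5-(triisopropylsilyloxy)phenyl]-3,7-dimethyloct-6-en-3-ol | CC(C)=CCC[C@@](C)(O)CCc1cc(O[Si](C(C)C)(C(C)C)C(C)C)cc(C)c1I
F2 | step 16 | 1-{2-[(2S,6E)-9-[(2R)-2,8-dimethyl-6-(triisopropylsilyloxy)chroman-2-yl]-6-methylnon-6-en-2-yl]-1,3-dithian-2-yl}-3-methylbut-2-en-1-ol, both C10' epimers | CC(C)=CC(O)C1(SCCCS1)[C@@H](C)CCC/C(C)=C/CC[C@]2(C)CCc3cc(O[Si](C(C)C)(C(C)C)C(C)C)cc(C)c3O2
F3 | step 17 | (1S)-1-{2-[(2S,6E)-9-[(2R)-2,8-dimethyl-6-(triisopropylsilyloxy)chroman-2-yl]-6-methylnon-6-en-2-yl]-1,3-dithian-2-yl}-3-methylbut-2-en-1-ol | CC(C)=C[C@H](O)C1(SCCCS1)[C@@H](C)CCC/C(C)=C/CC[C@]2(C)CCc3cc(O[Si](C(C)C)(C(C)C)C(C)C)cc(C)c3O2
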